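**Retrosynthetic overview**
1. The triene goes on last, because it would not survive singlet oxygen, I+ or tin radicals. Its central C=C comes from an HWE reaction on an (E)-enal, which is made by cross-metathesis of a terminal alkene carried through the whole route.
2. Ring B (γ-lactone, formed second): the C1 carboxyl closes onto C4 of a Δ4-1,2-dioxine, with I+ standing in for H+, followed by C–I → C–H. A chiral catalyst lets only the (3S,6S) acid lactonise.
3. Ring A (1,2-dioxine, formed first): suprafacial [4+2] addition of singlet O2 to the free (3E,5Z)-4,6-dimethyl-3,5-dienoic acid. The alkene geometry becomes the C3/C6 relative configuration.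
4. The diene is made in one flask. Propyne carbocupration sets 5Z, and Pd coupling with (E)-4-iodopent-3-enoic acid sets 3E.

Numbering used in the text: C1 lactone C=O, C2 CH2, C3 CH–OO, C4 C(Me)–O–acyl, C5 ring CH2, C6 C(Me)(chain)–OO. The target is (3S,4S,6S); the C6-methyl lies on the lactone face, and the chain lies on the face of the C4-methyl and H3.

Of the pseudo-enantiomeric (DHQ)2PHAL and (DHQD)2PHAL, the one that favours the (3S,6S) acid in step 5 is chosen by an analytical run.

**Step 1**
Reactants: 1 pent-3-yn-1-ol
Product: 3 (E)-4-iodopent-3-en-1-ol, via bis-zirconocene alkenyl alkoxide 2 (not isolated)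
Conditions: Cp2ZrHCl (2.5 equiv), THF, 0 °C → rt, dark; then I2, 0 °C
Reagents that add atoms: iodine, II
Why: In this hydrozirconation–iodinolysis the first equivalent of Cp2ZrHCl only deprotonates the alcohol, syn Zr–H addition equilibrated by the excess hydride puts zirconium on the less hindered methyl-bearing carbon, and iodinolysis with retention gives the E vinyl iodide.

**Step 2**
Reactants: 3 (E)-4-iodopent-3-en-1-ol
Product: 4 (E)-4-iodopent-3-enoic acid
Conditions: TEMPO (0.2 equiv), PhI(OAc)2 (2.2 equiv), MeCN–H2O 1:1, rt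
Reagents that add atoms: water, O
Why: The nitroxyl/PhI(OAc)2 oxidation takes the primary alcohol through the aldehyde hydrate to the acid under near-neutral conditions that neither touch the vinyl iodide nor move the β,γ-alkene into conjugation.

**Step 3**
Reactants: 5 10-bromodec-1-ene; 6 propyne; 4 (E)-4-iodopent-3-enoic acid
Product: 11 (3E,5Z)-4,6-dimethylhexadeca-3,5,15-trienoic acid, via dec-9-enylmagnesium bromide 7 (not isolated), via (Z)-alkenylcopper 8 (not isolated), via (Z)-alkenylzinc bromide 9 (not isolated), via sodium iodopentenoate 10 (not isolated)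
Conditions: 5, Mg, Et2O, reflux; CuBr·SMe2, Et2O–Me2S, −45 °C; 6 (3 equiv), −25 °C, then purge; ZnBr2, THF, −25 °C; 10 (from 4, NaH, THF, 0 °C), Pd(PPh3)4 (5 mol %), −20 °C → rt; cold 1 M HCl
Reagents that add atoms: none
Why: Normant carbocupration adds the alkylcopper syn across propyne with copper on the terminal carbon, so the chain ends cis to the metal, and Cu-to-Zn exchange followed by Negishi-type coupling on zerovalent palladium joins both alkenyl partners with retention, which fixes the 3E,5Z diene.

**Step 4**
Reactants: 11 (3E,5Z)-4,6-dimethylhexadeca-3,5,15-trienoic acid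
Product: 12 rac-2-[(3S*,6S*)-6-(dec-9-en-1-yl)-4,6-dimethyl-3,6-dihydro-1,2-dioxin-3-yl]acetic acid (CH2CO2H and C6-methyl cis)
Conditions: O2, meso-tetraphenylporphyrin (0.5 mol %), white LED, CH2Cl2, −20 °C
Reagents that add atoms: dioxygen, O=O
Why: In this sensitised photooxygenation, the suprafacial [4+2] cycloaddition of singlet oxygen to the s-cis diene (the event proposed for the natural peroxide ring) places the two "outside" groups, CH2CO2H and C6-methyl, cis and so turns the 3E,5Z geometry into the C3/C6 relative configuration, while the monosubstituted terminal alkene is inert to singlet oxygen.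

**Step 5**
Reactants: 12 racemic dioxine acetic acid
Product: 13 (3S,4S,4aR,7aS)-3-(dec-9-en-1-yl)-4-iodo-3,4a-dimethyltetrahydrofuro[3,2-c][1,2]dioxin-6(3H)-one (cis-fused; iodine on C5 anti to the lactone oxygen on C4)
Conditions: (DHQ)2PHAL or (DHQD)2PHAL (10 mol %, pseudo-enantiomer favouring the (3S,6S) acid), N-iodosuccinimide (0.5 equiv), CHCl3–toluene 1:1, −40 °C, dark; cold aq NaHCO3 wash
Reagents that add atoms: N-iodosuccinimide, O=C1CCC(=O)N1I
Why: Proposed new method: this is a kinetic resolution by catalytic asymmetric 5-exo iodolactonisation, in which the carboxylate of 12 ion-pairs with a protonated quinuclidine of the cinchona dimer while the catalyst pocket holds the I+ donor, and because the acetic acid arm can reach C4 only from its own face (iodine must arrive anti, so the cis fusion and C4 follow from C3), the two enantiomers must offer opposite alkene faces to the bound iodine and react at different rates, so the faster (3S,6S) acid is taken to 13 at no more than 45–50 % conversion and the (3R,6R) acid is washed out with base; the closest known reaction types are cinchona-dimer-catalysed enantioselective halolactonisation and kinetic resolution of β-substituted olefinic acids by catalytic bromolactonisation.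

**Step 6**
Reactants: 13 iodolactone
Product: 14 (3S,4aS,7aS)-3-(dec-9-en-1-yl)-3,4a-dimethyltetrahydrofuro[3,2-c][1,2]dioxin-6(3H)-one
Conditions: Bu3SnH (1.5 equiv, 0.5 M), Et3B (0.2 equiv), trace air, toluene, 0 °C
Reagents that add atoms: none
Why: In this radical chain dehalogenation the high stannane concentration and low temperature let hydrogen transfer to the C5 radical outrun its attack on the neighbouring O–O bond, and since C5 becomes a CH2 group no stereocentre of the target is touched.

**Step 7**
Reactants: 14 terminal-alkene peroxylactone; 15 (E)-crotonaldehyde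
Product: 16 (E)-11-[(3S,4aS,7aS)-3,4a-dimethyl-6-oxotetrahydrofuro[3,2-c][1,2]dioxin-3-yl]undec-2-enal
Conditions: 15 (5 equiv), second-generation Hoveyda–Grubbs catalyst RuCl2(H2IMes)(=CH-C6H4-2-OiPr) (5 mol %), CH2Cl2, 40 °C
Reagents that add atoms: none
Why: Olefin cross-metathesis between a readily reacting terminal alkene and an electron-poor enal is selective for the cross product and strongly E-selective, and the hindered dialkyl peroxide and the lactone are spectators to the ruthenium carbene.

**Step 8**
Reactants: 17 (E)-1-bromopent-2-ene; 18 triethyl phosphite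
Product: 19 diethyl [(E)-pent-2-en-1-yl]phosphonate
Conditions: neat, 130 °C, EtBr distilled off
Reagents that add atoms: none
Why: The Michaelis–Arbuzov reaction proceeds by direct SN2 attack of phosphorus on the primary allylic bromide and keeps the E alkene.

**Step 9**
Reactants: 16 enal; 19 pentenylphosphonate
Product: 21 target, (3S,4aS,7aS)-3-[(9E,11E,13E)-hexadeca-9,11,13-trien-1-yl]-3,4a-dimethyltetrahydrofuro[3,2-c][1,2]dioxin-6(3H)-one, via lithiated phosphonate 20 (not isolated)
Conditions: 19 (1.15 equiv), LiN(SiMe3)2 (1.05 equiv), THF, −78 °C; then 16, −78 → 0 °C; aq NH4Cl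
Reagents that add atoms: none
Why: In this Horner–Wadsworth–Emmons olefination the pre-formed allylic phosphonate anion attacks the aldehyde through its α-carbon faster than it deprotonates the lactone, elimination gives the new central alkene E between two E alkenes that are carried in, and any retro-oxa-Michael opening at C3 is reversible and can only reclose to the same cis-fused ring.

**Compound list**
1 | pent-3-yn-1-ol | CC#CCCO | starting material
2 | (E)-alkenylzirconocene chloride of the zirconocene alkoxide of 1 | C/C(=C\CCO[Zr](Cl)(C1C=CC=C1)C1C=CC=C1)[Zr](Cl)(C1C=CC=C1)C1C=CC=C1 | intermediate (not isolated)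
3 | (E)-4-iodopent-3-en-1-ol | C/C(I)=C\CCO | intermediate
4 | (E)-4-iodopent-3-enoic acid | C/C(I)=C\CC(=O)O | intermediate
5 | 10-bromodec-1-ene | C=CCCCCCCCCBr | starting material
6 | propyne | CC#C | starting material
7 | dec-9-enylmagnesium bromide | C=CCCCCCCCC[Mg]Br | intermediate (not isolated)
8 | [(1Z)-2-methyldodeca-1,11-dien-1-yl]copper (MgBr2/SMe2 complex) | C=CCCCCCCCC/C(C)=C\[Cu] | intermediate (not isolated)
9 | [(1Z)-2-methyldodeca-1,11-dien-1-yl]zinc bromide | C=CCCCCCCCC/C(C)=C\[Zn]Br | intermediate (not isolated)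
10 | sodium (E)-4-iodopent-3-enoate | C/C(I)=C\CC(=O)[O-].[Na+] | intermediate (not isolated)
11 | (3E,5Z)-4,6-dimethylhexadeca-3,5,15-trienoic acid | C=CCCCCCCCC/C(C)=C\C(C)=C\CC(=O)O | intermediate
12 | rac-2-[(3S*,6S*)-6-(dec-9-en-1-yl)-4,6-dimethyl-3,6-dihydro-1,2-dioxin-3-yl]acetic acid (racemate; the (3S,6S) enantiomer is drawn) | C=CCCCCCCCC[C@@]1(C)C=C(C)[C@H](CC(=O)O)OO1 | intermediate
13 | (3S,4S,4aR,7aS)-3-(dec-9-en-1-yl)-4-iodo-3,4a-dimethyltetrahydrofuro[3,2-c][1,2]dioxin-6(3H)-one | C=CCCCCCCCC[C@@]1(C)[C@@H](I)[C@]2(C)OC(=O)C[C@@H]2OO1 | intermediate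
14 | (3S,4aS,7aS)-3-(dec-9-en-1-yl)-3,4a-dimethyltetrahydrofuro[3,2-c][1,2]dioxin-6(3H)-one | C=CCCCCCCCC[C@@]1(C)C[C@]2(C)OC(=O)C[C@@H]2OO1 | intermediate
15 | (E)-crotonaldehyde | C/C=C/C=O | starting material
16 | (E)-11-[(3S,4aS,7aS)-3,4a-dimethyl-6-oxotetrahydrofuro[3,2-c][1,2]dioxin-3-yl]undec-2-enal | O=C/C=C/CCCCCCCC[C@@]1(C)C[C@]2(C)OC(=O)C[C@@H]2OO1 | intermediate
17 | (E)-1-bromopent-2-ene | CC/C=C/CBr | starting material
18 | triethyl phosphite | CCOP(OCC)OCC | starting material
19 | diethyl [(E)-pent-2-en-1-yl]phosphonate | CC/C=C/CP(=O)(OCC)OCC | intermediate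
20 | lithium salt of the α-carbanion of 19 | [Li+].CC/C=C/[CH-]P(=O)(OCC)OCC | intermediate (not isolated)
21 | (3S,4aS,7aS)-3-[(9E,11E,13E)-hexadeca-9,11,13-trien-1-yl]-3,4a-dimethyltetrahydrofuro[3,2-c][1,2]dioxin-6(3H)-one | CC/C=C/C=C/C=C/CCCCCCCC[C@@]1(C)C[C@]2(C)OC(=O)C[C@@H]2OO1 | target

**Step count**
- Total steps: 9.
- Longest linear sequence: 8 steps (1 → 3 → 4 → 11 → 12 → 13 → 14 → 16 → 21).

**Steps most likely to fail**

Step 5. The selectivity factor of the resolution is unknown, and the yield cannot exceed 50 %. The fallback sets out from 12 and comes back at 13, and it moves the resolution onto a covalent auxiliary. Compound 12 is coupled with (S)-1-phenylethylamine (EDC·HCl, HOBt, CH2Cl2, 0 °C). This gives the (3S,6S,1'S)-amide F4 and the (3R,6R,1'S)-amide F5, which are diastereomers and are separated on silica. F4 is then iodolactonised through its amide oxygen (I2, THF–H2O, 0 °C). The reaction passes through the iodo imidate F6, whose hydrolysis in the same flask releases the amine and gives 13.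

Step 4. One alkyl group on C6 always points into the s-cis diene, so ene hydroperoxides and a stereochemically leaky stepwise addition compete with the cycloaddition. The fallback sets out from 3 and comes back at 12. It changes the order of oxidation events: dioxygen is brought in at the alcohol level, the substrate class for which this cycloaddition pattern is established, and the carboxyl group is made only after the peroxide ring exists. Compound 3 is turned with NaH into sodium (E)-4-iodopent-3-en-1-olate F1. F1 is coupled with alkenylzinc 9 under Pd(PPh3)4, as 10 was, to give (3E,5Z)-4,6-dimethylhexadeca-3,5,15-trien-1-ol F2. This neutral dienol is photooxygenated (O2, tetraphenylporphyrin, CH2Cl2, −20 °C) to the racemic dioxine ethanol F3. TEMPO/PhI(OAc)2 in MeCN–H2O then oxidises F3 to 12.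

Step 9. A strong base meets a lactone whose β-position carries the peroxide, and the E/Z ratio of the new alkene may fall short. The fallback sets out from 14 and comes back at 21. It replaces the carbonyl olefination by a stereoretentive sp2–sp2 coupling under weak base. Compound 14 undergoes cross-metathesis with vinylboronic acid pinacol ester (second-generation Hoveyda–Grubbs catalyst, CH2Cl2, 40 °C) to give the (E)-alkenyl pinacol boronate F7. Separately, (E)-pent-2-enal is converted by Takai olefination (CHI3, CrCl2, THF, 0 °C) into (1E,3E)-1-iodohexa-1,3-diene F8. Suzuki–Miyaura coupling of F7 with F8 (PdCl2(dppf) 5 mol %, aq K3PO4, THF, rt; the chelating phosphine leaves no free phosphine to reduce the O–O bond) gives 21.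

**Further compounds**
F1 | step 4 | sodium (E)-4-iodopent-3-en-1-olate | C/C(I)=C\CC[O-].[Na+]
F2 | step 4 | (3E,5Z)-4,6-dimethylhexadeca-3,5,15-trien-1-ol | C=CCCCCCCCC/C(C)=C\C(C)=C\CCO
F3 | step 4 | rac-2-[(3S*,6S*)-6-(dec-9-en-1-yl)-4,6-dimethyl-3,6-dihydro-1,2-dioxin-3-yl]ethanol (the (3S,6S) enantiomer is drawn) | C=CCCCCCCCC[C@@]1(C)C=C(C)[C@H](CCO)OO1
F4 | step 5 | 2-[(3S,6S)-6-(dec-9-en-1-yl)-4,6-dimethyl-3,6-dihydro-1,2-dioxin-3-yl]-N-[(1S)-1-phenylethyl]acetamide | C=CCCCCCCCC[C@@]1(C)C=C(C)[C@H](CC(=O)N[C@@H](C)c2ccccc2)OO1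
F5 | step 5 | 2-[(3R,6R)-6-(dec-9-en-1-yl)-4,6-dimethyl-3,6-dihydro-1,2-dioxin-3-yl]-N-[(1S)-1-phenylethyl]acetamide | C=CCCCCCCCC[C@]1(C)C=C(C)[C@@H](CC(=O)N[C@@H](C)c2ccccc2)OO1
F6 | step 5 | N-[(1S)-1-phenylethyl] imidate of iodolactone 13 | C=CCCCCCCCC[C@@]1(C)[C@@H](I)[C@]2(C)OC(=N[C@@H](C)c3ccccc3)C[C@@H]2OO1
F7 | step 9 | (3S,4aS,7aS)-3,4a-dimethyl-3-[(E)-10-(4,4,5,5-tetramethyl-1,3,2-dioxaborolan-2-yl)dec-9-en-1-yl]tetrahydrofuro[3,2-c][1,2]dioxin-6(3H)-one | CC1(C)OB(/C=C/CCCCCCCC[C@@]2(C)C[C@]3(C)OC(=O)C[C@@H]3OO2)OC1(C)C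
F8 | step 9 | (1E,3E)-1-iodohexa-1,3-diene | CC/C=C/C=C/I
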